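The runs come from a simulation from invented constants; scatter was added.

Charge reagent per solid substrate: 1.20 in Wednesday's and 1.20 in Thursday's. So reckon the percent of target from what one target costs in reagent.

| setting | south-east | north-east | north-west | Wednesday's | Thursday's |
|---|---|---|---|---|---|
| solid substrate | 14 mM | 14 mM | 15 mM | 10 mM | 14 mM |
| reagent | 8.8 mM | 11 mM | 16.8 mM | 12.0 mM | 16.8 mM |
| temperature | 0 °C | 11 °C | 0 °C | 5 °C | 5 °C |
| remark | run made earlier | run made earlier | run made earlier |  |  |
| time |  |  |  | 20 h | 20 h |

| run | time / h | target / % |
|---|---|---|
| south-east | 4.00 | 7.6 |
| south-east | 8.00 | 16.1 |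
| south-east | 12.0 | 21.9 |
| south-east | 15.0 | 25.6 |
| south-east | 20.0 | 28.8 |
| north-east | 2.00 | 7.1 |
| north-east | 5.00 | 19.5 |
| north-east | 10.0 | 32.2 |
| north-east | 15.0 | 37.9 |
| north-east | 20.0 | 40.2 |
| north-west | 1.50 | 3.3 |
| north-west | 3.00 | 7.7 |
| north-west | 6.00 | 16.7 |
| north-west | 10.0 | 26.2 |
| north-west | 20.0 | 39.1 |

(readings scatter by 0.3 percentage points)

- target is meant together with its crystals
- solid, in amounts per volume of the solution: crystals, solid substrate
- candidate steps: starting material + 2 reagent -> side product; crystals <-> target; solid substrate <-> starting material; starting material + reagent -> target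
- at the start none of the solid substrate is in solution
- what has only dissolved of solid substrate counts as not reacted

- which of the two ends with the higher amount of target, in percent of the solid substrate charged ("neither" if they lie within 2 percentage points) (Wednesday's / Thursday's / neither)
- target at the end, in percent of the solid substrate charged, Wednesday's
- target at the end, in percent of the solid substrate charged, Thursday's

Solid substrate dissolves to starting material. Starting material takes one reagent to target, or two reagent to side product.

Start from the north-east run. It rises 2.3 percentage points in its last 5.00 h, so treat its reagent as spent. Then 11 mM bought 5.63 mM of target, or 1.95: the reagent price, reagent spent per target formed.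

Now compare the two steps at one moment. Side product over target goes as a selectivity factor times reagent, so the momentary price is one plus two times that product. Reagent drifts from its charge towards nothing, so take the mean price as one plus the factor times the charge. The reading gives a factor of 0.0868 mM⁻¹.

Wednesday's then pays 2.04 and Thursday's 2.46. Their ceilings are 58.8% and 48.8%.

Next, time. At 0 °C the last readings reach 80.8% of their ceiling in the south-east run and 85.8% in the north-west run. Put 5 °C near the middle, between these and the full ceiling taken at 11 °C. That gives 90.4% for Wednesday's and 92.9% for Thursday's, so 53.1% and 45.4%.

The weak link is Wednesday's solid: 10 mM, against 14 mM in the south-east run. Reforge it: let the approach run at a rate proportional to the solid charged. That puts Wednesday's at 81.3% of its ceiling, so I commit to 47.8%, still higher than Thursday's by 2.4 points.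

The forecast says Wednesday's, with 51% and 46%, and grounds the win on the reagent: “Reagent exhaustion then caps target”. Its Wednesday figure stands above mine.

The flasks give Wednesday's: 49.3% against 44.8%.

    starting material + 2 reagent → side product (k = 2000 L² mol⁻² h⁻¹, Ea = 46.0 kJ mol⁻¹)
    crystals ⇌ target, rate k2*(cs2 - [target]) while solid is left; crystals form when [target] > cs2 (solubility = 6.20 mM, k = 67.0 h⁻¹)
    solid substrate ⇌ starting material, rate k3*(cs3 - [starting material]) while solid is left; crystals form when [starting material] > cs3 (solubility = 5.70 mM, k = 0.520 h⁻¹)
    starting material + reagent → target (k = 20.0 L mol⁻¹ h⁻¹, Ea = 49.0 kJ mol⁻¹)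
    (constants at 5 °C)

Wednesday's has spent 88.8% of its reagent at 20.0 h, a price so far of 2.16, higher than the mean price 2.04. At that time in Wednesday's the target step uses 3.7 times the reagent of the side step. Read the same flask at 3.0 d: 2.0% of the reagent remains, so the mean price gives 57.6% of target. That flask holds 58.9% of target and 29.4% of side product, a price of 2.00.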